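**Assumption:** 3-(3,4-dimethoxyphenyl)prop-2-ynoic acid (7) is taken as a catalogue compound. The only chiral intermediate (14) is racemic and transient.

## Analysis of the target

Pebrellin (18, C19H18O8) is a flavone: a 4H-chromen-4-one (rings A and C) with a 3,4-dimethoxyphenyl group (ring B) on C2. It has no stereocentre, so the whole problem is one of substitution pattern. Ring A is fully substituted: C5 and C6 carry free hydroxyls, C7 and C8 carry methoxy groups, C8a carries the ring oxygen O1 and C4a the C4 carbonyl. The sensitive parts are the 5,6-catechol, which air oxidises in base, and the pyranone, which strong hydroxide can open at C2. Once a free O5 is present, an opened pyranone can re-close on either oxygen flanking C4a, which would exchange the 5,6-dihydroxy-7,8-dimethoxy pattern for the 5,8-dihydroxy-6,7-dimethoxy one. The difficulty therefore lies in placing and differentiating the five oxygens of ring A, not in rings B and C. The strategy rests on reading C6(O)–C7(OMe)–C8(OMe)–C8a(O) as a 2-silyloxy-3,4-dimethoxyfuran: its four carbons become C8a, C8, C7 and C6, its ring oxygen becomes the C6 hydroxyl and its silyloxy oxygen becomes O1. C5 and C4a are then the two carbons of an alkyne that already carries the C4 carbonyl, with a bromine standing in for O5.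

## Retrosynthetic reasoning

**C5–O.** The last bond cut is C5–O, which leads from 18 back to the 5-bromo-6-hydroxyflavone 17; the forward reaction is a copper-catalysed hydroxylation of the aryl bromide. Cutting here keeps the catechol out of the synthesis until the final step. It also means that, as long as C5 carries bromine, O8a is the only oxygen ortho to C4a, so ring C can close in one direction only and an opened pyranone can only return to 17. The forward step must exchange a hindered, electron-rich bromide; the peri C4 carbonyl and the ortho phenoxide are placed to hold copper at that carbon.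

**O1–C2.** Ring C of 17 is opened at O1–C2, giving the aryl alkynyl ketone 15, whose O8a is silylated and whose C6 hydroxyl is free. In the forward direction fluoride frees O8a (hydroquinone 16), and the phenoxide adds to the alkyne carbon bearing ring B in a 6-endo-dig closure. This cut is chosen because the ynone is the form in which C4, C3, C2 and ring B can be carried through the ring A construction as one unit. The forward step must favour 6-endo over 5-exo closure.

**C6–C5 and C8a–C4a (key disconnection).** Ring A of 15 is cut at these two bonds, which returns it through the oxygen-bridged adduct 14 to the siloxyfuran 6 and the bromodiynone 13. This is the only disconnection that delivers all six ring A substituents in the right order in one operation from two small, unsymmetrical pieces. The four oxygens come differentiated (O6 free, O8a silylated, two methyl ethers), bromine marks C5, and the carbon chain of ring C is already on C4a. The forward reaction must join the unsubstituted furan α-carbon to the bromine-bearing alkyne carbon, must use the bromoalkyne and not the aryl alkyne, and must open the oxygen bridge at the silyloxy bridgehead.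

**Furan 6.** The O–Si bond is cut to give butenolide 5, and the enol O–Me bond to give the tetronic acid 4. The C3–C4 bond of 4 is cut by a Dieckmann disconnection to the diester 3, and the ester C–O bond of 3 leads to methyl glycolate (1) and methoxyacetyl chloride (2). The C3 methoxy group is present from the start, so no oxidation of the ring is needed.

**Diynone 13.** The C–Br bond is cut to the alkynylsilane 12. The bond between the carbonyl carbon and the silylated alkyne is cut to the N-methoxy-N-methylamide 9 and the acetylide 11, made from ethynyltrimethylsilane (10). Amide 9 comes from acid 7 through its chloride 8. The ketone is formed from an amide so that the addition stops after one acetylide.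

## Alternatives that were turned down

**Alternative 1:** ring A from a four-membered ring.
- Disconnection: the phenol A1 (2-ethoxy-5,6-dimethoxy-4-(methoxymethoxy)phenol) is cut at C5–C6 and traced to the cyclobutenone A2, which would come from a squaric diester and a metallated enol ether.
- Forward key step: heating A2 in toluene opens the four-membered ring to a dienylketene (the oxygen substituent turning outward, the vinyl group inward), and a six-electron electrocyclisation then tautomerisation gives A1.
- For: the cascade is intramolecular, its regiochemistry is fixed by connectivity, and all five oxygens arrive differentiated. On reliability of the key step this alternative is stronger than the chosen one.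
- Against: in A1 the future C4a is a C–H between two oxygens. The free phenol must be masked, the ring metalated and acylated at its most hindered position, ring C closed, and the C5 ethyl ether removed selectively beside four methyl ethers. That is five or six operations after the key step, against two.
- Comparison: the chosen strategy gives up some certainty in the key step, but ring A arrives with the whole carbon skeleton of the flavone attached.

**Alternative 2:** ring C closed at O1–C8a.
- Disconnection: the protected flavone A3 is cut at O1–C8a to the bromoaryl 1,3-diketone A4.
- Forward key step: a copper catalyst with a phenanthroline-type ligand and carbonate base couples the enolate oxygen with the C8a–Br carbon; acid then removes the two methoxymethyl groups to give 18.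
- For: the ring closure is known and has one possible direction. The end game is a mild acetal cleavage with no hydroxide near the flavone, which is stronger than the last step of the chosen route.
- Against: A4 needs a benzene ring with six different substituents in fixed order. This must be built by stepwise substitution and protection of a simpler arene, so the real difficulty of the target is moved to a long linear opening with several regiochemical decisions.
- Comparison: the chosen strategy solves the ring A pattern in the key step itself and needs no oxygen protecting group other than the silyl group that the furan brings.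

**Alternative 3:** ring A by double Claisen condensation.
- Disconnection: the triketone A5 is cut at C4a–C5 and C4a–C8a to the dianion of the diketone A7 and the butenolide ester A6, available from L-ascorbic acid A8.
- Forward key step: the terminal carbon of the A7 dianion acylates first at the ester and then at the lactone carbonyl of A6, and the ring aromatises by enolisation.
- For: it is the shortest on paper, needs no protecting group, and takes the ring A oxygens from a cheap natural product. On step count it is stronger than the chosen route.
- Against: the C2–H of A6 is α to an ester and γ to the butenolide carbonyl, so the basic dianion is likely to deprotonate it and form an aromatic furanolate. In addition A5 has hydroxyls on both carbons flanking the acyl group, so cyclodehydration can give 18 or its isomer A9 with nothing in the structure to decide.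
- Comparison: in the chosen route the bromine on C5 removes this ambiguity, and the ring-forming step pairs a nucleophile with an electrophile and has no competing acid–base reaction.

Key step: step 8

## Route

Step 1
Reactants: 1 methyl glycolate; 2 methoxyacetyl chloride
Product: 3 methyl 2-[(methoxyacetyl)oxy]acetate
Conditions: pyridine, CH2Cl2, 0 °C → rt
Reagents that add atoms: none
Why: Esterification of a primary alcohol with an acid chloride; pyridine is used in place of a trialkylamine so that 2 is not converted into methoxyketene.

Step 2
Reactants: 3 methyl 2-[(methoxyacetyl)oxy]acetate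
Product: 4 4-hydroxy-3-methoxyfuran-2(5H)-one
Conditions: LiN(SiMe3)2 (2.2 equiv), THF, −78 → 0 °C; then 1 M HCl
Reagents that add atoms: none
Why: Dieckmann condensation of an α-acyloxy ester, the standard tetronic acid synthesis: the enolate of the methoxyacetyl CH2 attacks the methyl ester in a 5-exo-trig closure, and the second equivalent of base traps the product as its vinylogous carboxylate, which makes the closure irreversible.

Step 3
Reactants: 4 4-hydroxy-3-methoxyfuran-2(5H)-one
Product: 5 3,4-dimethoxyfuran-2(5H)-one
Conditions: Me2SO4, K2CO3, acetone, reflux
Reagents that add atoms: dimethyl sulfate, COS(=O)(=O)OC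
Why: O-alkylation of a vinylogous acid; C3 is already substituted, so C-alkylation is disfavoured, and a hard methylating agent with carbonate gives the 4-O-methyl tetronate as with other tetronic acids.

Step 4
Reactants: 5 3,4-dimethoxyfuran-2(5H)-one
Product: 6 tert-butyl[(3,4-dimethoxyfuran-2-yl)oxy]dimethylsilane
Conditions: TBSOTf, Et3N, CH2Cl2, 0 °C; filtered through basic alumina and used at once
Reagents that add atoms: tert-butyldimethylsilyl trifluoromethanesulfonate, CC(C)(C)[Si](C)(C)OS(=O)(=O)C(F)(F)F
Why: Soft enolisation of a butenolide: the carbonyl oxygen is silylated and the amine removes the γ-proton at C5, which aromatises the ring; this is the usual preparation of 2-silyloxyfurans from butenolides and tetronates.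

Step 5
Reactants: 7 3-(3,4-dimethoxyphenyl)prop-2-ynoic acid
Product: 9 3-(3,4-dimethoxyphenyl)-N-methoxy-N-methylprop-2-ynamide, via 3-(3,4-dimethoxyphenyl)prop-2-ynoyl chloride 8 (not isolated)
Conditions: (COCl)2, cat. DMF, CH2Cl2, 0 °C → rt, evaporate; then MeNH(OMe)·HCl, pyridine, CH2Cl2, 0 °C
Reagents that add atoms: N,O-dimethylhydroxylamine hydrochloride, CNOC.Cl; oxalyl chloride, O=C(Cl)C(=O)Cl (supplies only the chlorine of intermediate 8)
Why: Acid chloride formation and N-acylation (Weinreb amide synthesis); the aryl-substituted alkyne is a weak Michael acceptor, so acylation of the amine at 0 °C should outrun conjugate addition.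

Step 6
Reactants: 9 3-(3,4-dimethoxyphenyl)-N-methoxy-N-methylprop-2-ynamide; 10 ethynyltrimethylsilane
Product: 12 1-(3,4-dimethoxyphenyl)-5-(trimethylsilyl)penta-1,4-diyn-3-one, via lithium (trimethylsilyl)acetylide 11 (not isolated)
Conditions: 10, n-BuLi, THF, −78 °C; then 9, −78 → −30 °C; poured into cold 1 M HCl
Reagents that add atoms: n-butyllithium, [Li]CCCC (supplies only the lithium of intermediate 11)
Why: Weinreb ketone synthesis: the N-methoxy-N-methylamide takes up one acetylide and releases the ketone only on quench, and the cold acidic quench protonates the liberated amine before it can add to the diynone.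

Step 7
Reactants: 12 1-(3,4-dimethoxyphenyl)-5-(trimethylsilyl)penta-1,4-diyn-3-one
Product: 13 1-bromo-5-(3,4-dimethoxyphenyl)penta-1,4-diyn-3-one
Conditions: NBS (1.1 equiv), AgNO3 (10 mol %), acetone, rt, dark; used without storage
Reagents that add atoms: N-bromosuccinimide, O=C1CCC(=O)N1Br
Why: Silver-catalysed bromodesilylation of an alkynylsilane through the silver acetylide, a standard route to 1-bromoalkynes including bromoalkynyl ketones; the dimethoxyphenyl ring is deactivated toward NBS by the conjugated ynone.

Step 8
Reactants: 6 tert-butyl[(3,4-dimethoxyfuran-2-yl)oxy]dimethylsilane; 13 1-bromo-5-(3,4-dimethoxyphenyl)penta-1,4-diyn-3-one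
Product: 15 1-[2-bromo-6-(tert-butyldimethylsilyloxy)-3-hydroxy-4,5-dimethoxyphenyl]-3-(3,4-dimethoxyphenyl)prop-2-yn-1-one, via 7-oxanorbornadiene cycloadduct 14 (not isolated)
Conditions: 6 (1.3 equiv), toluene, −20 °C → rt, argon, dark; then SiO2
Reagents that add atoms: none
Why: The siloxyfuran is a cyclic ketene acetal diene whose most nucleophilic terminus is the unsubstituted α-carbon, and the bromoalkynyl ketone is an electron-poor dienophile whose most electrophilic terminus is the bromine-bearing β-carbon, so a normal-demand, asynchronous (4+2) cycloaddition should join these two atoms (C6–C5) and then the silyloxy carbon to the α-carbon of the ynone (C8a–C4a). This closes the six-membered carbocycle of ring A intermolecularly as the oxygen-bridged diene 14. In 14 the bridge C–O bond at the silyloxy bridgehead is an acetal bond and ionises to a silyloxy-stabilised, doubly allylic cation; loss of the proton at the other bridgehead aromatises the ring, so the former furan oxygen becomes the free C6 hydroxyl and the silyl group stays on O8a. The closest known reaction type is the Diels–Alder addition of 2-alkoxy- and 2-silyloxyfurans to acetylenic esters and ketones with opening to para-oxygenated phenols, together with the use of haloalkynyl carbonyl compounds as dienophiles for furans. The two bridgehead stereocentres of 14 are racemic and disappear on aromatisation, so no stereocontrol is required. Regioselectivity is secured by the matched polarisation of the two partners and by the fact that the hindered silyloxy carbon bonds to the less hindered inner alkyne carbon late in the transition state. Site selectivity between the two alkynes is secured by the donor aryl group, which lowers the electrophilicity of its own alkyne and shields it, while bromine leaves the other alkyne linear and open. Toluene is chosen to keep the addition as concerted as possible and so to suppress ionic side paths.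

Step 9
Reactants: 15 1-[2-bromo-6-(tert-butyldimethylsilyloxy)-3-hydroxy-4,5-dimethoxyphenyl]-3-(3,4-dimethoxyphenyl)prop-2-yn-1-one
Product: 17 5-bromo-2-(3,4-dimethoxyphenyl)-6-hydroxy-7,8-dimethoxy-4H-chromen-4-one, via desilylated hydroquinone ynone 16 (not isolated)
Conditions: KF (3 equiv), 18-crown-6, dry degassed DMF, 0 °C → rt, argon; then 1 M HCl
Reagents that add atoms: none
Why: Fluoride cleaves the aryl silyl ether and the O8a phenoxide adds to the aryl-bearing alkyne carbon in a 6-endo-dig oxa-Michael closure; aprotic fluoride conditions are the known way to steer o-hydroxyaryl ynones to chromones, because the 6-endo allenolate is carbonyl-stabilised while the 5-exo vinyl anion is not and reverts. With bromine on C5 only one oxygen flanks the ketone, so a single flavone can form.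

Step 10
Reactants: 17 5-bromo-2-(3,4-dimethoxyphenyl)-6-hydroxy-7,8-dimethoxy-4H-chromen-4-one
Product: 18 pebrellin, 2-(3,4-dimethoxyphenyl)-5,6-dihydroxy-7,8-dimethoxy-4H-chromen-4-one
Conditions: CuI (10 mol %), N,N′-bis(4-hydroxy-2,6-dimethylphenyl)oxalamide (10 mol %), LiOH·H2O (4 equiv), degassed DMSO/H2O (4:1), 80 °C, argon; then 1 M HCl
Reagents that add atoms: lithium hydroxide monohydrate, [Li+].[OH-].O
Why: Copper-catalysed Ullmann-type hydroxylation of an aryl bromide; the peri C4 carbonyl and the ortho phenoxide can chelate copper at C5, and the corresponding alkoxide exchange is routine on bromo-hydroxyflavones. The medium is degassed because the catecholate product is air-sensitive.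

## Compound list

1 | methyl glycolate | COC(=O)CO | starting material
2 | methoxyacetyl chloride | COCC(=O)Cl | starting material
3 | methyl 2-[(methoxyacetyl)oxy]acetate | COCC(=O)OCC(=O)OC | intermediate
4 | 4-hydroxy-3-methoxyfuran-2(5H)-one | COC1=C(O)COC1=O | intermediate
5 | 3,4-dimethoxyfuran-2(5H)-one | COC1=C(OC)C(=O)OC1 | intermediate
6 | tert-butyl[(3,4-dimethoxyfuran-2-yl)oxy]dimethylsilane | COc1coc(O[Si](C)(C)C(C)(C)C)c1OC | intermediate
7 | 3-(3,4-dimethoxyphenyl)prop-2-ynoic acid | COc1ccc(C#CC(=O)O)cc1OC | starting material
8 | 3-(3,4-dimethoxyphenyl)prop-2-ynoyl chloride | COc1ccc(C#CC(=O)Cl)cc1OC | intermediate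
9 | 3-(3,4-dimethoxyphenyl)-N-methoxy-N-methylprop-2-ynamide | COc1ccc(C#CC(=O)N(C)OC)cc1OC | intermediate
10 | ethynyltrimethylsilane | C#C[Si](C)(C)C | starting material
11 | lithium (trimethylsilyl)acetylide | [Li]C#C[Si](C)(C)C | intermediate
12 | 1-(3,4-dimethoxyphenyl)-5-(trimethylsilyl)penta-1,4-diyn-3-one | COc1ccc(C#CC(=O)C#C[Si](C)(C)C)cc1OC | intermediate
13 | 1-bromo-5-(3,4-dimethoxyphenyl)penta-1,4-diyn-3-one | COc1ccc(C#CC(=O)C#CBr)cc1OC | intermediate
14 | 1-[3-bromo-1-(tert-butyldimethylsilyloxy)-5,6-dimethoxy-7-oxabicyclo[2.2.1]hepta-2,5-dien-2-yl]-3-(3,4-dimethoxyphenyl)prop-2-yn-1-one (racemic) | COC1=C(OC)C2(O[Si](C)(C)C(C)(C)C)OC1C(Br)=C2C(=O)C#Cc1ccc(OC)c(OC)c1 | intermediate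
15 | 1-[2-bromo-6-(tert-butyldimethylsilyloxy)-3-hydroxy-4,5-dimethoxyphenyl]-3-(3,4-dimethoxyphenyl)prop-2-yn-1-one | COc1ccc(C#CC(=O)c2c(Br)c(O)c(OC)c(OC)c2O[Si](C)(C)C(C)(C)C)cc1OC | intermediate
16 | 1-(2-bromo-3,6-dihydroxy-4,5-dimethoxyphenyl)-3-(3,4-dimethoxyphenyl)prop-2-yn-1-one (present as its potassium phenoxide) | COc1ccc(C#CC(=O)c2c(Br)c(O)c(OC)c(OC)c2O)cc1OC | intermediate
17 | 5-bromo-2-(3,4-dimethoxyphenyl)-6-hydroxy-7,8-dimethoxy-4H-chromen-4-one | COc1ccc(-c2cc(=O)c3c(Br)c(O)c(OC)c(OC)c3o2)cc1OC | intermediate
18 | pebrellin, 2-(3,4-dimethoxyphenyl)-5,6-dihydroxy-7,8-dimethoxy-4H-chromen-4-one | COc1ccc(-c2cc(=O)c3c(O)c(O)c(OC)c(OC)c3o2)cc1OC | target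

## Step count and least certain steps

Total step count: 10. Longest linear sequence: 7 steps (steps 1, 2, 3, 4, 8, 9, 10); the diynone branch (steps 5, 6, 7) joins at step 8.

**Step 8 (key step).** The addition may run stepwise. The furan α-carbon then adds to the bromine-bearing carbon to give a zwitterion, and its vinyl anion can expel bromide, so the furan is alkynylated and not annulated. Attack of the ketene acetal on bromine, silyl transfer within the zwitterion, and hydrolysis of the siloxyfuran before it reacts are further losses. The fallback removes the leaving group from the dienophile and introduces bromine afterwards. It sets out from 9 and 6. Ethynylmagnesium bromide in THF at 0 °C with a cold acidic quench should give 1-(3,4-dimethoxyphenyl)penta-1,4-diyn-3-one F1. Cycloaddition of 6 to the terminal alkyne of F1 in toluene, with ethynyl ketones being established dienophiles for this furan-to-phenol annulation and the polarity match unchanged, should give 1-[2-(tert-butyldimethylsilyloxy)-5-hydroxy-3,4-dimethoxyphenyl]-3-(3,4-dimethoxyphenyl)prop-2-yn-1-one F2. In F2, C5 is the only unsubstituted carbon of ring A and lies ortho to the free hydroxyl, so N-bromosuccinimide in CH2Cl2 at −20 °C (electrophilic ortho-bromination of a phenol) should return to the route at 15.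

**Step 10.** Hot aqueous hydroxide may open the pyranone at C2, and once O5 is in place reclosure on the other flanking oxygen would scramble the ring A pattern. Slow copper insertion at the crowded, electron-rich bromide could lead to reductive loss of bromine, and the catecholate may be oxidised by traces of air. The fallback avoids hydroxide and sets out from 17. Sodium benzyloxide (benzyl alcohol, NaH) with CuI in DMF at 110 °C, the benzyl analogue of the methoxide exchange used on bromo-hydroxyflavones, should give 5-(benzyloxy)-2-(3,4-dimethoxyphenyl)-6-hydroxy-7,8-dimethoxy-4H-chromen-4-one F3. Hydrogenolysis (H2, Pd/C, ethyl acetate, rt) then returns to the route at 18.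

**Step 9.** Closure may go 5-exo-dig to the five-membered benzofuranone ring if a proton source traps the vinyl anion, and the C6 phenol of the substrate is such a source. The hydroquinone dianion of 16 may also be oxidised to a quinone if air is not excluded. The fallback fixes the site of attack before O8a is freed and sets out from 15. Diethylamine in ethanol at rt should add to the ynone to give the enaminone (2E)-1-[2-bromo-6-(tert-butyldimethylsilyloxy)-3-hydroxy-4,5-dimethoxyphenyl]-3-(diethylamino)-3-(3,4-dimethoxyphenyl)prop-2-en-1-one F4. Tetrabutylammonium fluoride in THF then removes the silyl group, and the phenoxide displaces the amine at the only electrophilic carbon by addition–elimination. Only the six-membered ring can form, and the route is rejoined at 17.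

**Step 2.** Intermolecular Claisen condensation, cleavage of the acyloxy ester by liberated methoxide, or O-to-C acyl shift from the glycolate enolate may compete with ring closure. The fallback forms the C3–C4 bond intermolecularly and sets out from 2. Methanol and pyridine should give methyl methoxyacetate F5. Its lithium enolate (LiN(iPr)2, 2 equiv, THF, −78 °C) is C-acylated with acetoxyacetyl chloride to give methyl 4-acetoxy-2-methoxy-3-oxobutanoate F6. HCl in methanol removes the acetate, the γ-hydroxy-β-keto ester lactonises, and the route is rejoined at 4.

## Further compounds

F1 | step 8 | 1-(3,4-dimethoxyphenyl)penta-1,4-diyn-3-one | COc1ccc(C#CC(=O)C#C)cc1OC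
F2 | step 8 | 1-[2-(tert-butyldimethylsilyloxy)-5-hydroxy-3,4-dimethoxyphenyl]-3-(3,4-dimethoxyphenyl)prop-2-yn-1-one | COc1ccc(C#CC(=O)c2cc(O)c(OC)c(OC)c2O[Si](C)(C)C(C)(C)C)cc1OC
F3 | step 10 | 5-(benzyloxy)-2-(3,4-dimethoxyphenyl)-6-hydroxy-7,8-dimethoxy-4H-chromen-4-one | COc1ccc(-c2cc(=O)c3c(OCc4ccccc4)c(O)c(OC)c(OC)c3o2)cc1OC
F4 | step 9 | (2E)-1-[2-bromo-6-(tert-butyldimethylsilyloxy)-3-hydroxy-4,5-dimethoxyphenyl]-3-(diethylamino)-3-(3,4-dimethoxyphenyl)prop-2-en-1-one | CCN(CC)/C(=C/C(=O)c1c(Br)c(O)c(OC)c(OC)c1O[Si](C)(C)C(C)(C)C)c1ccc(OC)c(OC)c1
F5 | step 2 | methyl methoxyacetate | COCC(=O)OC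
F6 | step 2 | methyl 4-acetoxy-2-methoxy-3-oxobutanoate (racemic) | COC(=O)C(OC)C(=O)COC(C)=O
A1 | alternative 1 | 2-ethoxy-5,6-dimethoxy-4-(methoxymethoxy)phenol | CCOc1cc(OCOC)c(OC)c(OC)c1O
A2 | alternative 1 | 4-[(Z)-2-ethoxyethenyl]-2,3-dimethoxy-4-(methoxymethoxy)cyclobut-2-en-1-one (racemic) | CCO/C=C\C1(OCOC)C(OC)=C(OC)C1=O
A3 | alternative 2 | 2-(3,4-dimethoxyphenyl)-7,8-dimethoxy-5,6-bis(methoxymethoxy)-4H-chromen-4-one | COCOc1c(OCOC)c(OC)c(OC)c2oc(-c3ccc(OC)c(OC)c3)cc(=O)c12
A4 | alternative 2 | 1-[2-bromo-3,4-dimethoxy-5,6-bis(methoxymethoxy)phenyl]-3-(3,4-dimethoxyphenyl)propane-1,3-dione | COCOc1c(OCOC)c(OC)c(OC)c(Br)c1C(=O)CC(=O)c1ccc(OC)c(OC)c1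
A5 | alternative 3 | 1-(3,4-dimethoxyphenyl)-3-(2,3,6-trihydroxy-4,5-dimethoxyphenyl)propane-1,3-dione | COc1ccc(C(=O)CC(=O)c2c(O)c(O)c(OC)c(OC)c2O)cc1OC
A6 | alternative 3 | methyl (2S)-3,4-dimethoxy-5-oxo-2,5-dihydrofuran-2-carboxylate | COC(=O)[C@H]1OC(=O)C(OC)=C1OC
A7 | alternative 3 | 1-(3,4-dimethoxyphenyl)butane-1,3-dione | CC(=O)CC(=O)c1ccc(OC)c(OC)c1
A8 | alternative 3 | L-ascorbic acid | OC[C@H](O)[C@H]1OC(=O)C(O)=C1O
A9 | alternative 3 | 2-(3,4-dimethoxyphenyl)-5,8-dihydroxy-6,7-dimethoxy-4H-chromen-4-one | COc1ccc(-c2cc(=O)c3c(O)c(OC)c(OC)c(O)c3o2)cc1OC
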